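**Retrosynthetic overview**

1. Feature: in the lactone (O1, C2=O, C3, C4, C5), C4 is bonded both to C3 and to the benzylic carbon C7' that carries the 3-hydroxy-4-methoxyphenyl ring (ring A). C4–C7' can therefore be one vinyl unit that takes a carbon group at C4 and ring A at C7'.
2. Target ⇐ trans lactone dibenzyl ether 24 (hydrogenolysis; C3 equilibration) ⇐ γ-hydroxy acid (O1–C2 lactonisation, the only ring closure, made late) ⇐ C2 acid by anti-Markovnikov hydroboration and oxidation of the C3=C2 methylene; C5–OH by CH2 insertion into the C4–B bond.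
3. Key disconnection: C3–C4 and C7'–ring A are made together from alkenyl boronate 7 (C2, C3, C7, ring B), vinyllithium 13 (C4, C7') and aryl triflate 11 (ring A) by a palladium/MandyPhos conjunctive coupling that sets C4.
4. 7 ⇐ 4-bromo-2-methoxyphenol + 2,3-dibromopropene; 11 ⇐ 3-(benzyloxy)-4-methoxybenzaldehyde; 13 ⇐ tetravinylstannane.

Key step: step 7

Assumption: the (Sp,Sp) enantiomer of the MandyPhos ligand is taken to give the (R) boronate at C4; if a test run shows the opposite sense, the mirror-image ligand is used with no other change.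

**Route**

Step 1
Reactants: 1 4-bromo-2-methoxyphenol
Product: 2 1-(benzyloxy)-4-bromo-2-methoxybenzene
Conditions: BnBr, K2CO3, DMF, rt
Reagents that add atoms: benzyl bromide, BrCc1ccccc1
Why: Williamson ether synthesis on the phenoxide; the aryl bromide is inert under these conditions.

Step 2
Reactants: 2 1-(benzyloxy)-4-bromo-2-methoxybenzene; 3 2,3-dibromopropene
Product: 5 1-(benzyloxy)-4-(2-bromoprop-2-en-1-yl)-2-methoxybenzene, via arylmagnesium bromide 4 (not isolated)
Conditions: Mg, I2 (cat.), THF, 50 °C; then 3, CuI (5 mol%), THF, −20 °C to rt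
Reagents that add atoms: none
Why: Grignard formation followed by copper-assisted allylic substitution at the allylic bromide of 3 (direct and allyl-transposed attack give the same product), the vinylic bromide staying untouched.

Step 3
Reactants: 5 1-(benzyloxy)-4-(2-bromoprop-2-en-1-yl)-2-methoxybenzene
Product: 7 2-{3-[4-(benzyloxy)-3-methoxyphenyl]prop-1-en-2-yl}-4,4,5,5-tetramethyl-1,3,2-dioxaborolane, via alkenyllithium 6 (not isolated)
Conditions: t-BuLi (2 equiv), Et2O/THF, −78 °C; then 2-isopropoxy-4,4,5,5-tetramethyl-1,3,2-dioxaborolane, −78 °C to rt; H2O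
Reagents that add atoms: 2-isopropoxy-4,4,5,5-tetramethyl-1,3,2-dioxaborolane, CC(C)OB1OC(C)(C)C(C)(C)O1
Why: Bromine–lithium exchange at −78 °C should outrun deprotonation of the benzylic/allylic CH2, and the alkenyllithium is borylated by the isopropoxy boronate with loss of isopropoxide.

Step 4
Reactants: 8 3-(benzyloxy)-4-methoxybenzaldehyde
Product: 10 3-(benzyloxy)-4-methoxyphenol, via aryl formate 9 (not isolated)
Conditions: mCPBA, CH2Cl2, 0 °C to rt; aq. NaHCO3/Na2S2O3 wash; then K2CO3 (cat.), MeOH, rt
Reagents that add atoms: mCPBA, O=C(OO)c1cccc(Cl)c1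
Why: Baeyer–Villiger (Dakin-type) oxidation, in which the electron-rich aryl group migrates in preference to hydrogen to give the aryl formate, which is then cleaved by transesterification.

Step 5
Reactants: 10 3-(benzyloxy)-4-methoxyphenol
Product: 11 3-(benzyloxy)-4-methoxyphenyl trifluoromethanesulfonate
Conditions: Tf2O, pyridine, CH2Cl2, 0 °C
Reagents that add atoms: trifluoromethanesulfonic anhydride, O=S(=O)(OS(=O)(=O)C(F)(F)F)C(F)(F)F
Why: O-sulfonylation of the phenol gives the aryl triflate needed for oxidative addition without introducing halide.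

Step 6
Reactants: 12 tetravinylstannane
Product: 13 vinyllithium
Conditions: n-BuLi, pentane, rt; precipitate filtered under argon, washed with pentane, dissolved in Et2O and titrated
Reagents that add atoms: n-butyllithium, [Li]CCCC
Why: Tin–lithium exchange precipitates halide-free vinyllithium from pentane, which matters because lithium halide would suppress the cationic palladium pathway of step 7.

Step 7
Reactants: 7 2-{3-[4-(benzyloxy)-3-methoxyphenyl]prop-1-en-2-yl}-4,4,5,5-tetramethyl-1,3,2-dioxaborolane; 13 vinyllithium; 11 3-(benzyloxy)-4-methoxyphenyl trifluoromethanesulfonate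
Product: 15 2-[(2R)-1-[3-(benzyloxy)-4-methoxyphenyl]-3-{[4-(benzyloxy)-3-methoxyphenyl]methyl}but-3-en-2-yl]-4,4,5,5-tetramethyl-1,3,2-dioxaborolane, via lithium bis(alkenyl)borate 14 (not isolated)
Conditions: 7, Et2O, 0 °C; 13 (1.0 equiv), 0 °C to rt; solvent exchanged for THF; 11 (1.1 equiv), Pd(OAc)2 (2 mol%), (Sp,Sp)-MandyPhos [1,1'-bis(bis(3,5-dimethylphenyl)phosphino)-2,2'-bis((R)-α-(dimethylamino)benzyl)ferrocene] (2.4 mol%), THF, 60 °C
Reagents that add atoms: none
Why: Vinyllithium adds to the boron of 7 to give the ate complex 14; zerovalent palladium formed from Pd(OAc)2 and the ligand inserts into the C–O bond of triflate 11 to give a cationic aryl complex of divalent palladium, which binds the unsubstituted vinyl group of 14 and triggers anti 1,2-migration of the 1,1-disubstituted alkenyl group from boron to C4 (C3–C4 bond), leaving palladium on C7', and reductive elimination then forms the C7'–aryl bond. The closest known reaction type is the palladium/MandyPhos-catalysed enantioselective conjunctive cross-coupling of bis(alkenyl)borates carrying an α-substituted migrating alkenyl group with aryl triflates, which gives α-chiral allylic boronic esters of this kind. No ring is closed. The new stereocentre C4 is set by the chiral bisphosphine, which selects the face of the vinyl group that palladium binds while the migrating group arrives on the opposite face. The step needs site selectivity (palladium must bind the vinyl group and not the migrating alkene) and must outrun direct Suzuki-type transmetallation; the α-substituent makes the alkenyl group of 7 the poorer ligand, and the halide-free cationic palladium derived from the triflate favours alkene binding. The wide bite angle of the ligand should speed reductive elimination so that β-hydride loss from the C7' alkylpalladium intermediate does not compete.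

Step 8
Reactants: 15 (R)-allylic boronic ester from step 7
Product: 17 (2R)-2-{[3-(benzyloxy)-4-methoxyphenyl]methyl}-3-{[4-(benzyloxy)-3-methoxyphenyl]methyl}but-3-en-1-ol, via homologated boronic ester 16 (not isolated)
Conditions: BrCH2Cl, n-BuLi, THF, −78 °C to rt; then NaOH (3 M aq.), H2O2 (30%), 0 °C to rt
Reagents that add atoms: bromochloromethane, ClCBr; hydrogen peroxide, OO
Why: Matteson homologation, in which chloromethyllithium adds to boron and the secondary allylic carbon C4 migrates 1,2 with loss of chloride and retention of configuration; basic peroxide then oxidises the new primary C5–B bond.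

Step 9
Reactants: 17 (2R)-homoallylic alcohol from step 8
Product: 18 tert-butyldimethylsilyl ether of 17, [(2R)-2-{[3-(benzyloxy)-4-methoxyphenyl]methyl}-3-{[4-(benzyloxy)-3-methoxyphenyl]methyl}but-3-en-1-yl]oxy(tert-butyl)dimethylsilane
Conditions: TBSCl, imidazole, DMF, rt
Reagents that add atoms: tert-butyldimethylsilyl chloride, CC(C)(C)[Si](C)(C)Cl
Why: Silylation of the primary alcohol masks C5–OH so that only the C2 hydroxyl made next is oxidised, which fixes which carbon becomes the lactone carbonyl.

Step 10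
Reactants: 18 silyl ether from step 9
Product: 20 (3R)-2-{[4-(benzyloxy)-3-methoxyphenyl]methyl}-3-{[3-(benzyloxy)-4-methoxyphenyl]methyl}-4-[(tert-butyldimethylsilyl)oxy]butan-1-ol (both epimers at the future C3), via B-alkyl-9-borabicyclononane 19 (not isolated)
Conditions: 9-BBN dimer, THF, rt to 60 °C; then NaOH (3 M aq.), H2O2 (30%), 0 °C to rt
Reagents that add atoms: hydrogen peroxide, OO
Why: Anti-Markovnikov hydroboration–oxidation places the hydroxyl on the terminal carbon C2; C3 is created here with little control from C4, so both epimers are expected and are corrected in step 13.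

Step 11
Reactants: 20 primary alcohol from step 10
Product: 21 (3R)-2-{[4-(benzyloxy)-3-methoxyphenyl]methyl}-3-{[3-(benzyloxy)-4-methoxyphenyl]methyl}-4-[(tert-butyldimethylsilyl)oxy]butanoic acid (C3 epimers)
Conditions: TEMPO (20 mol%), PhI(OAc)2 (2.5 equiv), MeCN/H2O 1:1, rt
Reagents that add atoms: water, O
Why: Oxoammonium (TEMPO/PhI(OAc)2) oxidation takes the primary alcohol through the aldehyde hydrate to the acid and should leave the silyl ether, the benzyl ethers and the arenes alone.

Step 12
Reactants: 21 silyloxy acid from step 11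
Product: 23 (4R)-3-{[4-(benzyloxy)-3-methoxyphenyl]methyl}-4-{[3-(benzyloxy)-4-methoxyphenyl]methyl}dihydrofuran-2(3H)-one (cis/trans mixture at C3), via γ-hydroxy acid 22 (not isolated)
Conditions: HCl (2 M aq.), THF, rt to 40 °C
Reagents that add atoms: none
Why: Acid cleaves the primary silyl ether and the freed γ-hydroxy acid closes spontaneously to the five-membered lactone (acid-catalysed lactonisation forming O1–C2).

Step 13
Reactants: 23 lactone mixture from step 12
Product: 24 (3R,4R)-3-{[4-(benzyloxy)-3-methoxyphenyl]methyl}-4-{[3-(benzyloxy)-4-methoxyphenyl]methyl}dihydrofuran-2(3H)-one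
Conditions: DBU, toluene, 100 °C; residual cis isomer separated and resubjected
Reagents that add atoms: none
Why: Base-mediated epimerisation through the lactone enolate touches only C3 (C4 is not acidic) and should converge on the thermodynamically preferred trans lactone, which with C4 fixed as R is the (3R,4R) isomer.

Step 14
Reactants: 24 trans lactone dibenzyl ether
Product: 25 (3R,4R)-3-(4-hydroxy-3-methoxybenzyl)-4-(3-hydroxy-4-methoxybenzyl)dihydrofuran-2(3H)-one
Conditions: H2 (1 atm), Pd/C (10% Pd), EtOAc/MeOH, rt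
Reagents that add atoms: none
Why: Catalytic hydrogenolysis removes both benzyl aryl ethers; the lactone, the methyl ethers and both stereocentres are not affected.

**Compound list**

1 | 4-bromo-2-methoxyphenol | COc1cc(Br)ccc1O | starting material
2 | 1-(benzyloxy)-4-bromo-2-methoxybenzene | COc1cc(Br)ccc1OCc1ccccc1 | intermediate
3 | 2,3-dibromopropene | C=C(Br)CBr | starting material
4 | [4-(benzyloxy)-3-methoxyphenyl]magnesium bromide | COc1cc([Mg]Br)ccc1OCc1ccccc1 | intermediate
5 | 1-(benzyloxy)-4-(2-bromoprop-2-en-1-yl)-2-methoxybenzene | C=C(Br)Cc1ccc(OCc2ccccc2)c(OC)c1 | intermediate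
6 | {3-[4-(benzyloxy)-3-methoxyphenyl]prop-1-en-2-yl}lithium | [Li]C(=C)Cc1ccc(OCc2ccccc2)c(OC)c1 | intermediate
7 | 2-{3-[4-(benzyloxy)-3-methoxyphenyl]prop-1-en-2-yl}-4,4,5,5-tetramethyl-1,3,2-dioxaborolane | C=C(Cc1ccc(OCc2ccccc2)c(OC)c1)B1OC(C)(C)C(C)(C)O1 | intermediate
8 | 3-(benzyloxy)-4-methoxybenzaldehyde | COc1ccc(C=O)cc1OCc1ccccc1 | starting material
9 | 3-(benzyloxy)-4-methoxyphenyl formate | COc1ccc(OC=O)cc1OCc1ccccc1 | intermediate
10 | 3-(benzyloxy)-4-methoxyphenol | COc1ccc(O)cc1OCc1ccccc1 | intermediate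
11 | 3-(benzyloxy)-4-methoxyphenyl trifluoromethanesulfonate | COc1ccc(OS(=O)(=O)C(F)(F)F)cc1OCc1ccccc1 | intermediate
12 | tetravinylstannane | C=C[Sn](C=C)(C=C)C=C | starting material
13 | vinyllithium | [Li]C=C | intermediate
14 | lithium vinyl{3-[4-(benzyloxy)-3-methoxyphenyl]prop-1-en-2-yl}(pinacolato)borate | [Li+].C=C[B-]1(C(=C)Cc2ccc(OCc3ccccc3)c(OC)c2)OC(C)(C)C(C)(C)O1 | intermediate
15 | 2-[(2R)-1-[3-(benzyloxy)-4-methoxyphenyl]-3-{[4-(benzyloxy)-3-methoxyphenyl]methyl}but-3-en-2-yl]-4,4,5,5-tetramethyl-1,3,2-dioxaborolane | COc1ccc(C[C@@H](B2OC(C)(C)C(C)(C)O2)C(=C)Cc2ccc(OCc3ccccc3)c(OC)c2)cc1OCc1ccccc1 | intermediate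
16 | 2-[(2R)-2-{[3-(benzyloxy)-4-methoxyphenyl]methyl}-3-{[4-(benzyloxy)-3-methoxyphenyl]methyl}but-3-en-1-yl]-4,4,5,5-tetramethyl-1,3,2-dioxaborolane | COc1ccc(C[C@@H](CB2OC(C)(C)C(C)(C)O2)C(=C)Cc2ccc(OCc3ccccc3)c(OC)c2)cc1OCc1ccccc1 | intermediate
17 | (2R)-2-{[3-(benzyloxy)-4-methoxyphenyl]methyl}-3-{[4-(benzyloxy)-3-methoxyphenyl]methyl}but-3-en-1-ol | COc1ccc(C[C@@H](CO)C(=C)Cc2ccc(OCc3ccccc3)c(OC)c2)cc1OCc1ccccc1 | intermediate
18 | tert-butyldimethylsilyl ether of 17 | COc1ccc(C[C@@H](CO[Si](C)(C)C(C)(C)C)C(=C)Cc2ccc(OCc3ccccc3)c(OC)c2)cc1OCc1ccccc1 | intermediate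
19 | B-alkyl-9-borabicyclo[3.3.1]nonane from hydroboration of 18 (C3 epimers) | COc1ccc(C[C@@H](CO[Si](C)(C)C(C)(C)C)C(CB2C3CCCC2CCC3)Cc2ccc(OCc3ccccc3)c(OC)c2)cc1OCc1ccccc1 | intermediate
20 | (3R)-2-{[4-(benzyloxy)-3-methoxyphenyl]methyl}-3-{[3-(benzyloxy)-4-methoxyphenyl]methyl}-4-[(tert-butyldimethylsilyl)oxy]butan-1-ol (C3 epimers) | COc1ccc(C[C@@H](CO[Si](C)(C)C(C)(C)C)C(CO)Cc2ccc(OCc3ccccc3)c(OC)c2)cc1OCc1ccccc1 | intermediate
21 | (3R)-2-{[4-(benzyloxy)-3-methoxyphenyl]methyl}-3-{[3-(benzyloxy)-4-methoxyphenyl]methyl}-4-[(tert-butyldimethylsilyl)oxy]butanoic acid (C3 epimers) | COc1ccc(C[C@@H](CO[Si](C)(C)C(C)(C)C)C(C(=O)O)Cc2ccc(OCc3ccccc3)c(OC)c2)cc1OCc1ccccc1 | intermediate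
22 | (3R)-2-{[4-(benzyloxy)-3-methoxyphenyl]methyl}-3-{[3-(benzyloxy)-4-methoxyphenyl]methyl}-4-hydroxybutanoic acid (C3 epimers) | COc1ccc(C[C@@H](CO)C(C(=O)O)Cc2ccc(OCc3ccccc3)c(OC)c2)cc1OCc1ccccc1 | intermediate
23 | (4R)-3-{[4-(benzyloxy)-3-methoxyphenyl]methyl}-4-{[3-(benzyloxy)-4-methoxyphenyl]methyl}dihydrofuran-2(3H)-one (C3 epimers) | COc1ccc(C[C@H]2COC(=O)C2Cc2ccc(OCc3ccccc3)c(OC)c2)cc1OCc1ccccc1 | intermediate
24 | (3R,4R)-3-{[4-(benzyloxy)-3-methoxyphenyl]methyl}-4-{[3-(benzyloxy)-4-methoxyphenyl]methyl}dihydrofuran-2(3H)-one | COc1ccc(C[C@H]2COC(=O)[C@@H]2Cc2ccc(OCc3ccccc3)c(OC)c2)cc1OCc1ccccc1 | intermediate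
25 | (3R,4R)-3-(4-hydroxy-3-methoxybenzyl)-4-(3-hydroxy-4-methoxybenzyl)dihydrofuran-2(3H)-one | COc1ccc(C[C@H]2COC(=O)[C@@H]2Cc2ccc(O)c(OC)c2)cc1O | target

**Totals**

Total step count: 14. Longest linear sequence: 11 steps (steps 1, 2, 3, 7, 8, 9, 10, 11, 12, 13, 14).

**Steps most likely to fail**

1. Step 7. An alkenyl group of the ate complex may be transferred directly to the arylpalladium species (Suzuki-type coupling) faster than the metallate shift, palladium may bind the substituted alkene, or the facial selectivity at C4 may be poor with this bulky migrating group. The fallback sets out from aldehyde 8 and returns at 24, replacing steps 7 to 13 with known lignan chemistry. Stobbe condensation of 8 with dimethyl succinate (NaOMe, MeOH, reflux) should give (E)-4-[3-(benzyloxy)-4-methoxyphenyl]-3-(methoxycarbonyl)but-3-enoic acid F1. Asymmetric hydrogenation of F1 with [Rh(cod)2]BF4 and a chiral bisphosphine of the enantiomer leading to R should give (3R)-4-[3-(benzyloxy)-4-methoxyphenyl]-3-(methoxycarbonyl)butanoic acid F2. Reduction of the ester in the presence of the carboxylate salt with Ca(BH4)2 (from CaCl2 and NaBH4 in EtOH), followed by acidification, should give (4R)-4-[3-(benzyloxy)-4-methoxybenzyl]dihydrofuran-2(3H)-one F3. Its lithium enolate (LiHMDS, THF, −78 °C) is alkylated anti to the C4 substituent with 4-(benzyloxy)-3-methoxybenzyl bromide F4, made from the commercial benzyl alcohol with PBr3, to give 24.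

2. Step 8. The short-lived carbenoid may decompose before it is captured by the hindered secondary allylic boronic ester, or the ate complex may revert instead of migrating, so that oxidation returns the non-homologated allylic alcohol. The fallback sets out from 15 and returns at 16. Dichloromethyllithium (CH2Cl2, n-BuLi, THF, −100 °C) is a longer-lived carbenoid, and with ZnCl2 to promote migration it should give the α-chloro boronic ester 2-[(2R)-1-chloro-2-{[3-(benzyloxy)-4-methoxyphenyl]methyl}-3-{[4-(benzyloxy)-3-methoxyphenyl]methyl}but-3-en-1-yl]-4,4,5,5-tetramethyl-1,3,2-dioxaborolane F5. LiBHEt3 then replaces chloride by hydride through a borohydride ate complex and 1,2-hydride shift to give 16, which is oxidised as in step 8.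

3. Step 3. The alkenyllithium may be quenched by proton transfer from the doubly activated benzylic/allylic CH2, or t-BuLi may dehydrobrominate the vinyl bromide towards the allene. The fallback sets out from 5 and returns at 7 without an organolithium: palladium-catalysed Miyaura borylation with bis(pinacolato)diboron, PdCl2(PPh3)2, PPh3 and KOPh in toluene at 50 °C. It makes no new compound (entry F0).

**Further compounds**

F1 | step 7 | (E)-4-[3-(benzyloxy)-4-methoxyphenyl]-3-(methoxycarbonyl)but-3-enoic acid | OC(=O)C/C(C(=O)OC)=C\c1ccc(OC)c(OCc2ccccc2)c1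
F2 | step 7 | (3R)-4-[3-(benzyloxy)-4-methoxyphenyl]-3-(methoxycarbonyl)butanoic acid | COc1ccc(C[C@H](CC(=O)O)C(=O)OC)cc1OCc1ccccc1
F3 | step 7 | (4R)-4-[3-(benzyloxy)-4-methoxybenzyl]dihydrofuran-2(3H)-one | COc1ccc(C[C@H]2COC(=O)C2)cc1OCc1ccccc1
F4 | step 7 | 4-(benzyloxy)-3-methoxybenzyl bromide | COc1cc(CBr)ccc1OCc1ccccc1
F5 | step 8 | 2-[(2R)-1-chloro-2-{[3-(benzyloxy)-4-methoxyphenyl]methyl}-3-{[4-(benzyloxy)-3-methoxyphenyl]methyl}but-3-en-1-yl]-4,4,5,5-tetramethyl-1,3,2-dioxaborolane | COc1ccc(C[C@@H](C(Cl)B2OC(C)(C)C(C)(C)O2)C(=C)Cc2ccc(OCc3ccccc3)c(OC)c2)cc1OCc1ccccc1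
F0 | step 3 | none | none
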